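All runs were generated by integration with made-up constants; noise was put on by code.

In the delta run, at 3.00 h, right-handed substrate reads 47.0% against 45.6% for left-handed substrate, an excess of 1.51%. At 40.0 h the two read 43.5% and 43.6%, each figure with a scatter of 0.3 percentage points.

the same everywhere: free catalyst 5 mol%

| run | left-handed substrate | right-handed substrate | reagent | remark | time |
|---|---|---|---|---|---|
| theta | 0.074 M | 0.074 M | 1 equiv | run made earlier |  |
| delta | 0.17 M | 0.17 M | 1 equiv | run made earlier |  |
| flask | 0.11 M | 0.11 M | 1.00 equiv |  | 30 h |

| run | time / h | right-handed substrate / % | left-handed substrate / % |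
|---|---|---|---|
| theta | 8.00 | 46.5 | 46.6 |
| theta | 15.0 | 46.3 | 45.8 |
| theta | 20.0 | 45.7 | 45.5 |
| theta | 30.0 | 45.5 | 45.1 |
| theta | 40.0 | 44.6 | 44.4 |
| delta | 3.00 | 47.0 | 45.6 |
| delta | 10.0 | 45.2 | 45.0 |
| delta | 15.0 | 44.5 | 44.6 |
| delta | 25.0 | 44.7 | 43.7 |
| delta | 40.0 | 43.5 | 43.6 |

(standard deviation of a reading: 0.3 percentage points)

- free catalyst is single-handed; left-handed substrate and right-handed substrate are mirror images of each other, charged as a racemate, each of them at the stated concentration
- the earlier runs were read with a standard deviation of 0.3 points

* whether the excess of right-handed substrate over left-handed substrate among what is left of the two reaches 99% by 30 h (yes / no)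
* the highest excess of right-handed substrate over left-handed substrate among what is left of the two up to 30 h

The bench rule for a single-handed catalyst on a racemate is kinetic resolution: one hand goes faster, so the excess of the other climbs with conversion. I apply it to the delta run and it stops working. What is left of the two falls from 92.6% to 87.1%, yet the excess reads −0.115% at the end instead of climbing. So I stop reckoning with conversion and reckon with what the catalyst can hold. I suppose that binding is quick, that the catalyst charge sits on left-handed substrate, and that the two are otherwise level:

c(free catalyst) as charged = 5 mol% of c(left-handed substrate) = 0.00550 M in the new flask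

hiding ceiling = c(free catalyst) / [2 c(left-handed substrate) − c(free catalyst)] = 2.56%

This hiding ceiling is the excess among the unbound two when the catalyst holds its full charge of one hand. Concentration cancels, so at this loading it is the same in theta, delta and the new flask. The wanted 99% is 38.7 times the ceiling, so for the new flask I say no. I expect a top under the ceiling, near the delta reading of 1.51%.

The forecast says no, with a top of 0.4% (range 0.1% to 1%), on the grounds of “almost no selectivity”. My own figure is higher than its figure.

The flask gives no and a top of 1.77%, which is 0.692 of the ceiling, so the forecast held. By 3.00 h the excess in the flask is already down to 1.10%, and at 30.0 h it stands at 0.0746%. The loss of reagent to self-condensation product is a part of why the flask has only 11.1% of the two reacted: the same flask without that step has 31.9% reacted at 30.0 h.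

    2 reagent → self-condensation product (k = 5.20 × 10⁻⁴ M⁻¹ s⁻¹)
    free catalyst → spent catalyst (k = 2.70 × 10⁻⁵ s⁻¹)
    reagent + catalyst intermediate A → free catalyst + left-handed product (k = 0.00210 M⁻¹ s⁻¹)
    left-handed substrate ⇌ right-handed substrate (k = 1.30 × 10⁻⁴ s⁻¹)
    free catalyst + right-handed substrate ⇌ catalyst intermediate B (K = 10.0 M⁻¹, k = 0.240 M⁻¹ s⁻¹)
    reagent + catalyst intermediate B → free catalyst + right-handed product (k = 6.40 × 10⁻⁴ M⁻¹ s⁻¹)
    free catalyst + left-handed substrate ⇌ catalyst intermediate A (K = 220 M⁻¹, k = 0.0290 M⁻¹ s⁻¹)

With 20 mol% of free catalyst the ceiling becomes 11.1%, and the same share of it gives 7.68%. That neighbour's computed top is 7.49%.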